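The route rests on cutting the C1–C10 bond of the ten-membered carbocycle. That ring is a cis,cis-cyclodeca-1,6-diene (C4=C5 and C9=C10 both ring-cis, hence little transannular strain) with an allylic carbinol (C1) beside the Z-configured C9=C10 bond. An intramolecular Ni/Cr (Nozaki–Hiyama–Kishi) addition of the Z-alkenyl iodide at C10 to a C1 aldehyde therefore closes the carbocycle in one operation, with retention of alkene geometry, on an open-chain precursor that already holds the trans-disubstituted α-methylene-γ-butyrolactone and the C8 ester. This precursor comes from a zinc Barbier coupling of a 3-(bromomethyl)butenolide with (Z)-3-iodobut-2-enal; C1 is finally set by oxidation and CBS reduction.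

Key step: step 15

Remark (assumptions): locants C1–C15 are germacranolide positions (C1 = ring CH(OH); C4 bears C15H2OH; C6 = lactone O–CH; C7 = ring-fusion CH; C8 = CH(O-acyl); C10 bears the C14 methyl; C11=C13 = exocyclic alkene; C12 = lactone C=O). CIP descriptors at C7/C8 change in the iodo compounds without change of geometry. The (S,S)-ProPhenol and (R)-CBS antipodes are assigned from the accepted models and would be exchanged if the sense proved opposite. TBDPS = tert-butyldiphenylsilyl, TBS = tert-butyldimethylsilyl.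

Step 1
Reactants: 1 but-2-yne-1,4-diol
Product: 2 4-(TBDPS-oxy)but-2-yn-1-ol
Conditions: TBDPSCl (0.3 equiv), imidazole, THF/DMF, 0 °C to rt
Reagents that add atoms: tert-butyl(chloro)diphenylsilane, CC(C)(C)[Si](Cl)(c1ccccc1)c1ccccc1
Why: Statistical monosilylation of a symmetrical diol used in excess (silyl ether formation), the unreacted diol being removed with water.

Step 2
Reactants: 2 4-(TBDPS-oxy)but-2-yn-1-ol
Product: 4 (Z)-4-(TBDPS-oxy)-3-iodobut-2-en-1-ol, via cyclic alkenylalanate 3 (not isolated)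
Conditions: Red-Al, THF, 0 °C; EtOAc; then I2, −78 to 0 °C
Reagents that add atoms: iodine, II
Why: Hydroxyl-directed trans-hydroalumination of the propargylic alcohol puts aluminium on the distal alkyne carbon cis to the carbinol carbon, and iodinolysis with retention should give the Z-iodoalkene that fixes the C4=C5 geometry.

Step 3
Reactants: 4 (Z)-4-(TBDPS-oxy)-3-iodobut-2-en-1-ol; 5 acrolein diethyl acetal
Product: 7 (E)-3-[(TBDPS-oxy)methyl]-6,6-diethoxyhex-2-en-1-ol, via B-(3,3-diethoxypropyl)-9-BBN 6 (not isolated)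
Conditions: 5, 9-BBN, THF, 0 °C to rt; then 4, PdCl2(dppf) (cat.), AsPh3, Cs2CO3, DMF/H2O, rt
Reagents that add atoms: none
Why: Anti-Markovnikov hydroboration followed by B-alkyl Suzuki–Miyaura coupling, which proceeds with retention at the iodoalkene and so places the C3 chain cis to C6.

Step 4
Reactants: 7 (E)-3-[(TBDPS-oxy)methyl]-6,6-diethoxyhex-2-en-1-ol
Product: 8 (E)-3-[(TBDPS-oxy)methyl]-6,6-diethoxyhex-2-enal
Conditions: MnO2, CH2Cl2, rt
Reagents that add atoms: none
Why: Neutral allylic oxidation with manganese dioxide should give the enal without E/Z isomerisation or loss of the acetal.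

Step 5
Reactants: 8 (E)-3-[(TBDPS-oxy)methyl]-6,6-diethoxyhex-2-enal; 9 tert-butyldimethyl(prop-2-yn-1-yloxy)silane
Product: 11 (4R,5E)-1-(TBS-oxy)-6-[(TBDPS-oxy)methyl]-9,9-diethoxynon-5-en-2-yn-4-ol, via methylzinc acetylide 10 (not isolated)
Conditions: Me2Zn, (S,S)-ProPhenol (20 mol%), Ph3PO (cat.), toluene, 0 °C
Reagents that add atoms: none
Why: Catalytic asymmetric alkynylation of an enal with a dinuclear zinc–ProPhenol complex, which delivers the alkynylzinc to the Si face of the aldehyde and so sets C6 as R under catalyst control.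

Step 6
Reactants: 11 (4R,5E)-1-(TBS-oxy)-6-[(TBDPS-oxy)methyl]-9,9-diethoxynon-5-en-2-yn-4-ol
Product: 13 (2Z,4R,5E)-1-(TBS-oxy)-6-[(TBDPS-oxy)methyl]-9,9-diethoxy-2-iodonona-2,5-dien-4-ol, via cyclic alkenylalanate 12 (not isolated)
Conditions: Red-Al, THF, 0 °C; EtOAc; then I2, −78 to 0 °C
Reagents that add atoms: iodine, II
Why: The same hydroxyl-directed trans-hydroalumination/iodination, now directed by the C6 hydroxyl, places iodine on C11 cis to C6, while the trisubstituted alkene is not reduced and C6 is untouched.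

Step 7
Reactants: 13 (2Z,4R,5E)-1-(TBS-oxy)-6-[(TBDPS-oxy)methyl]-9,9-diethoxy-2-iodonona-2,5-dien-4-ol
Product: 14 (5R)-5-[(1E)-2-[(TBDPS-oxy)methyl]-5,5-diethoxypent-1-en-1-yl]-3-[(TBS-oxy)methyl]furan-2(5H)-one
Conditions: PdCl2(PPh3)2 (cat.), CO (1 atm), K2CO3, THF, rt
Reagents that add atoms: carbon monoxide, [C-]#[O+]
Why: Palladium-catalysed carbonylative lactonisation of a (Z)-γ-hydroxy iodoalkene (oxidative addition, CO insertion, capture of the acylpalladium by the cis hydroxyl) builds the butenolide; the weak heterogeneous base is chosen to spare the doubly allylic C6–H.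

Step 8
Reactants: 14 (5R)-5-[(1E)-2-[(TBDPS-oxy)methyl]-5,5-diethoxypent-1-en-1-yl]-3-[(TBS-oxy)methyl]furan-2(5H)-one
Product: 15 (5R)-5-[(1E)-2-[(TBDPS-oxy)methyl]-5,5-diethoxypent-1-en-1-yl]-3-(hydroxymethyl)furan-2(5H)-one
Conditions: PPTS (cat.), EtOH, rt
Reagents that add atoms: none
Why: Mild acid ethanolysis cleaves the primary TBS ether selectively, the TBDPS ether being far slower and the diethyl acetal being degenerate in ethanol.

Step 9
Reactants: 15 (5R)-5-[(1E)-2-[(TBDPS-oxy)methyl]-5,5-diethoxypent-1-en-1-yl]-3-(hydroxymethyl)furan-2(5H)-one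
Product: 16 (5R)-3-(bromomethyl)-5-[(1E)-2-[(TBDPS-oxy)methyl]-5,5-diethoxypent-1-en-1-yl]furan-2(5H)-one
Conditions: CBr4, PPh3, CH2Cl2, 0 °C
Reagents that add atoms: carbon tetrabromide, BrC(Br)(Br)Br
Why: Appel bromination converts the primary allylic alcohol to the bromide under neutral conditions that avoid deprotonation at C6.

Step 10
Reactants: 17 but-2-yn-1-ol
Product: 19 (Z)-3-iodobut-2-en-1-ol, via cyclic alkenylalanate 18 (not isolated)
Conditions: Red-Al, THF, 0 °C; EtOAc; then I2, −78 to 0 °C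
Reagents that add atoms: iodine, II
Why: Hydroxyl-directed trans-hydroalumination/iodination gives the Z-iodoalkene that later becomes the ring-cis C9=C10 bond.

Step 11
Reactants: 19 (Z)-3-iodobut-2-en-1-ol
Product: 20 (Z)-3-iodobut-2-enal
Conditions: MnO2, CH2Cl2, rt, dark; used at once
Reagents that add atoms: none
Why: Neutral allylic oxidation should give the sensitive Z-enal without isomerisation.

Step 12
Reactants: 16 (5R)-3-(bromomethyl)-5-[(1E)-2-[(TBDPS-oxy)methyl]-5,5-diethoxypent-1-en-1-yl]furan-2(5H)-one; 20 (Z)-3-iodobut-2-enal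
Product: 22 (4R,5R)-5-[(1E)-2-[(TBDPS-oxy)methyl]-5,5-diethoxypent-1-en-1-yl]-4-[(1R,2Z)-1-hydroxy-3-iodobut-2-en-1-yl]-3-methylideneoxolan-2-one, via allylzinc bromide 21 (not isolated)
Conditions: Zn dust, sat. aq. NH4Cl/THF, 0 °C to rt
Reagents that add atoms: none
Why: Barbier allylation with a 3-(bromomethyl)butenolide, in which the allylzinc reacts through C7 (SE2′) to unveil the exocyclic methylene; attack anti to the C6 alkenyl group should set C7 (trans-lactone), and the ring-locked E-type allyl geometry in a chair transition state should place O8 anti to C6, i.e. the C8 epimer of the target.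

Step 13
Reactants: 22 (4R,5R)-5-[(1E)-2-[(TBDPS-oxy)methyl]-5,5-diethoxypent-1-en-1-yl]-4-[(1R,2Z)-1-hydroxy-3-iodobut-2-en-1-yl]-3-methylideneoxolan-2-one; 23 (S)-2-methylbutanoic acid
Product: 24 (1S,2Z)-1-[(2R,3S)-2-[(1E)-2-[(TBDPS-oxy)methyl]-5,5-diethoxypent-1-en-1-yl]-4-methylidene-5-oxooxolan-3-yl]-3-iodobut-2-en-1-yl (2S)-2-methylbutanoate
Conditions: PPh3, DIAD, toluene, 0 °C to rt
Reagents that add atoms: none
Why: Mitsunobu esterification, in which SN2 displacement of the alkoxyphosphonium by the carboxylate inverts C8 to the configuration of the target while the α-centre of the acid is untouched.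

Step 14
Reactants: 24 (1S,2Z)-1-[(2R,3S)-2-[(1E)-2-[(TBDPS-oxy)methyl]-5,5-diethoxypent-1-en-1-yl]-4-methylidene-5-oxooxolan-3-yl]-3-iodobut-2-en-1-yl (2S)-2-methylbutanoate
Product: 25 (1S,2Z)-1-[(2R,3S)-2-[(1E)-2-[(TBDPS-oxy)methyl]-5-oxopent-1-en-1-yl]-4-methylidene-5-oxooxolan-3-yl]-3-iodobut-2-en-1-yl (2S)-2-methylbutanoate
Conditions: LiBF4, MeCN/H2O (50:1), rt
Reagents that add atoms: water, O
Why: Mild Lewis-acid hydrolysis of the diethyl acetal should free the C1 aldehyde without touching the TBDPS ether, the allylic ester or the lactone.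

Step 15
Reactants: 25 (1S,2Z)-1-[(2R,3S)-2-[(1E)-2-[(TBDPS-oxy)methyl]-5-oxopent-1-en-1-yl]-4-methylidene-5-oxooxolan-3-yl]-3-iodobut-2-en-1-yl (2S)-2-methylbutanoate
Product: 27 15-O-TBDPS ether of the target as a mixture of C1 epimers (1RS,6R,7R,8R), via alkenylchromium(III) dichloride 26 (not isolated)
Conditions: CrCl2 (10 equiv), NiCl2 (cat.), DMSO/THF, rt, 0.003 M, syringe-pump addition of 25
Reagents that add atoms: none
Why: Ni(0) inserts into the C10–I bond with retention, the alkenyl group is passed to Cr(III), and the alkenylchromium adds to the C1 aldehyde, which is far more reactive toward it than the lactone, the ester or the acrylate unit. The closest known reaction type is the Nozaki–Hiyama–Kishi macrocyclisation of iodoalkene aldehydes to medium and large carbocycles. The ten-membered ring is closed in a 10-exo-trig mode by C10–C1 bond formation; the two ring-cis alkenes and the trans-lactone leave only a cis,cis-cyclodeca-1,6-diene to be formed, which carries little transannular strain. The new stereocentre C1 is under weak substrate control only (the chromium alkoxide should prefer the peripheral position), and this is not relied upon because both epimers converge in step 16. The step needs intramolecular over intermolecular coupling, secured by high dilution and slow addition, and retention of the Z geometry at C9=C10, secured by the stereospecific oxidative addition and transmetalation.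

Step 16
Reactants: 27 15-O-TBDPS ether of the target as a mixture of C1 epimers
Product: 28 15-O-TBDPS-1-oxo derivative (macrocyclic enone; 6R,7R,8R)
Conditions: Dess–Martin periodinane, NaHCO3, CH2Cl2, 0 °C to rt
Reagents that add atoms: none
Why: Dess–Martin oxidation of the secondary allylic alcohol converges both C1 epimers on one enone under buffered conditions that spare the silyl ether and the esters.

Step 17
Reactants: 28 15-O-TBDPS-1-oxo derivative
Product: 29 15-O-TBDPS ether of the target (1S,6R,7R,8R)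
Conditions: (R)-Me-CBS (1.5 equiv), catecholborane, toluene, −78 °C; MeOH, pH 7 buffer
Reagents that add atoms: none
Why: Corey–Bakshi–Shibata reduction, in which the oxazaborolidine binds the ketone with the α-methylalkenyl group (C10) as the large substituent and delivers hydride to the face that gives the 1S carbinol (reagent control); catecholborane at low temperature should leave the α-methylene lactone alone.

Step 18
Reactants: 29 15-O-TBDPS ether of the target
Product: 30 target, (1S,6R,7R,8R)-1,15-dihydroxy-8-[(2S)-2-methylbutanoyloxy]germacra-4,9(Z),11(13)-trien-6,12-olide (CNP0526758.1)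
Conditions: HF·pyridine, pyridine/THF, 0 °C to rt
Reagents that add atoms: none
Why: Buffered fluoride desilylation removes the TBDPS ether without acyl migration, Michael addition or lactone opening.

Compound list
1 | but-2-yne-1,4-diol | OCC#CCO | starting material
2 | 4-(TBDPS-oxy)but-2-yn-1-ol | OCC#CCO[Si](c1ccccc1)(c1ccccc1)C(C)(C)C | intermediate
3 | sodium cyclic alkenylalanate from 2 (Al on the carbon bearing CH2OTBDPS) | [Na+].COCCO[Al-]1(OCCOC)OCC=C1CO[Si](c2ccccc2)(c2ccccc2)C(C)(C)C | intermediate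
4 | (Z)-4-(TBDPS-oxy)-3-iodobut-2-en-1-ol | OC/C=C(\I)CO[Si](c1ccccc1)(c1ccccc1)C(C)(C)C | intermediate
5 | acrolein diethyl acetal (3,3-diethoxyprop-1-ene) | C=CC(OCC)OCC | starting material
6 | 9-(3,3-diethoxypropyl)-9-borabicyclo[3.3.1]nonane | CCOC(CCB1C2CCCC1CCC2)OCC | intermediate
7 | (E)-3-[(TBDPS-oxy)methyl]-6,6-diethoxyhex-2-en-1-ol | OC/C=C(\CCC(OCC)OCC)CO[Si](c1ccccc1)(c1ccccc1)C(C)(C)C | intermediate
8 | (E)-3-[(TBDPS-oxy)methyl]-6,6-diethoxyhex-2-enal | O=C/C=C(\CCC(OCC)OCC)CO[Si](c1ccccc1)(c1ccccc1)C(C)(C)C | intermediate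
9 | tert-butyldimethyl(prop-2-yn-1-yloxy)silane | C#CCO[Si](C)(C)C(C)(C)C | starting material
10 | methyl[3-(TBS-oxy)prop-1-yn-1-yl]zinc | C[Zn]C#CCO[Si](C)(C)C(C)(C)C | intermediate
11 | (4R,5E)-1-(TBS-oxy)-6-[(TBDPS-oxy)methyl]-9,9-diethoxynon-5-en-2-yn-4-ol | O[C@@H](C#CCO[Si](C)(C)C(C)(C)C)/C=C(\CCC(OCC)OCC)CO[Si](c1ccccc1)(c1ccccc1)C(C)(C)C | intermediate
12 | sodium cyclic alkenylalanate from 11 (Al on C11) | [Na+].COCCO[Al-]1(OCCOC)O[C@H](/C=C(\CCC(OCC)OCC)CO[Si](c2ccccc2)(c2ccccc2)C(C)(C)C)C=C1CO[Si](C)(C)C(C)(C)C | intermediate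
13 | (2Z,4R,5E)-1-(TBS-oxy)-6-[(TBDPS-oxy)methyl]-9,9-diethoxy-2-iodonona-2,5-dien-4-ol | O[C@@H](/C=C(\I)CO[Si](C)(C)C(C)(C)C)/C=C(\CCC(OCC)OCC)CO[Si](c1ccccc1)(c1ccccc1)C(C)(C)C | intermediate
14 | (5R)-5-[(1E)-2-[(TBDPS-oxy)methyl]-5,5-diethoxypent-1-en-1-yl]-3-[(TBS-oxy)methyl]furan-2(5H)-one | O=C1O[C@H](/C=C(\CCC(OCC)OCC)CO[Si](c2ccccc2)(c2ccccc2)C(C)(C)C)C=C1CO[Si](C)(C)C(C)(C)C | intermediate
15 | (5R)-5-[(1E)-2-[(TBDPS-oxy)methyl]-5,5-diethoxypent-1-en-1-yl]-3-(hydroxymethyl)furan-2(5H)-one | O=C1O[C@H](/C=C(\CCC(OCC)OCC)CO[Si](c2ccccc2)(c2ccccc2)C(C)(C)C)C=C1CO | intermediate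
16 | (5R)-3-(bromomethyl)-5-[(1E)-2-[(TBDPS-oxy)methyl]-5,5-diethoxypent-1-en-1-yl]furan-2(5H)-one | O=C1O[C@H](/C=C(\CCC(OCC)OCC)CO[Si](c2ccccc2)(c2ccccc2)C(C)(C)C)C=C1CBr | intermediate
17 | but-2-yn-1-ol | CC#CCO | starting material
18 | sodium cyclic alkenylalanate from 17 | [Na+].COCCO[Al-]1(OCCOC)OCC=C1C | intermediate
19 | (Z)-3-iodobut-2-en-1-ol | OC/C=C(\I)C | intermediate
20 | (Z)-3-iodobut-2-enal | O=C/C=C(\I)C | intermediate
21 | allylzinc bromide from 16 (Zn on C13) | O=C1O[C@H](/C=C(\CCC(OCC)OCC)CO[Si](c2ccccc2)(c2ccccc2)C(C)(C)C)C=C1C[Zn]Br | intermediate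
22 | (4R,5R)-5-[(1E)-2-[(TBDPS-oxy)methyl]-5,5-diethoxypent-1-en-1-yl]-4-[(1R,2Z)-1-hydroxy-3-iodobut-2-en-1-yl]-3-methylideneoxolan-2-one (C6 R, C7 R, C8 R; C8 epimeric to the target in space) | C=C1C(=O)O[C@H](/C=C(\CCC(OCC)OCC)CO[Si](c2ccccc2)(c2ccccc2)C(C)(C)C)[C@H]1[C@@H](O)/C=C(\I)C | intermediate
23 | (S)-2-methylbutanoic acid | CC[C@H](C)C(=O)O | starting material
24 | (1S,2Z)-1-[(2R,3S)-2-[(1E)-2-[(TBDPS-oxy)methyl]-5,5-diethoxypent-1-en-1-yl]-4-methylidene-5-oxooxolan-3-yl]-3-iodobut-2-en-1-yl (2S)-2-methylbutanoate (C6 R, C7 S, C8 S; target geometry) | C=C1C(=O)O[C@H](/C=C(\CCC(OCC)OCC)CO[Si](c2ccccc2)(c2ccccc2)C(C)(C)C)[C@H]1[C@H](OC(=O)[C@@H](C)CC)/C=C(\I)C | intermediate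
25 | (1S,2Z)-1-[(2R,3S)-2-[(1E)-2-[(TBDPS-oxy)methyl]-5-oxopent-1-en-1-yl]-4-methylidene-5-oxooxolan-3-yl]-3-iodobut-2-en-1-yl (2S)-2-methylbutanoate | C=C1C(=O)O[C@H](/C=C(\CCC=O)CO[Si](c2ccccc2)(c2ccccc2)C(C)(C)C)[C@H]1[C@H](OC(=O)[C@@H](C)CC)/C=C(\I)C | intermediate
26 | alkenylchromium(III) dichloride from 25 (Cr on C10, Z) | C=C1C(=O)O[C@H](/C=C(\CCC=O)CO[Si](c2ccccc2)(c2ccccc2)C(C)(C)C)[C@H]1[C@H](OC(=O)[C@@H](C)CC)/C=C(\[Cr](Cl)Cl)C | intermediate
27 | 15-O-TBDPS ether of the target, C1 epimers (1RS,6R,7R,8R) | C=C1C(=O)O[C@@H]2/C=C(/CO[Si](c3ccccc3)(c3ccccc3)C(C)(C)C)CCC(O)/C(C)=C\[C@@H](OC(=O)[C@@H](C)CC)[C@@H]12 | intermediate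
28 | 15-O-TBDPS-1-oxo macrocyclic enone (6R,7R,8R) | C=C1C(=O)O[C@@H]2/C=C(/CO[Si](c3ccccc3)(c3ccccc3)C(C)(C)C)CCC(=O)/C(C)=C\[C@@H](OC(=O)[C@@H](C)CC)[C@@H]12 | intermediate
29 | 15-O-TBDPS ether of the target (1S,6R,7R,8R) | C=C1C(=O)O[C@@H]2/C=C(/CO[Si](c3ccccc3)(c3ccccc3)C(C)(C)C)CC[C@H](O)/C(C)=C\[C@@H](OC(=O)[C@@H](C)CC)[C@@H]12 | intermediate
30 | CNP0526758.1, (1S,6R,7R,8R)-1,15-dihydroxy-8-[(2S)-2-methylbutanoyloxy]germacra-4,9(Z),11(13)-trien-6,12-olide | C=C1C(=O)O[C@@H]2/C=C(/CO)CC[C@H](O)/C(C)=C\[C@@H](OC(=O)[C@@H](C)CC)[C@@H]12 | target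

Total step count: 18. Longest linear sequence: 16 (steps 1–9 and 12–18).

Steps most likely to fail

1. Step 15 (key step). Intermolecular coupling or hydrodeiodination may outrun ring closure, or the alkenyl–metal intermediate may expel the allylic C8 carboxylate. The fallback exchanges the order of the two couplings, so that the carbocycle is closed last at C7–C8 by an intramolecular zinc Barbier allylation. It sets out from 14 and comes back at 30. LiBF4 in wet MeCN would turn 14 into the aldehyde F1. An intermolecular Ni/Cr coupling of F1 with the silyl ether F2 (from 19, TBSCl, imidazole), run with a Kishi oxazoline–sulfonamide ligand, would give the (1S)-allylic alcohol F3. TBSOTf/2,6-lutidine would give the C1 silyl ether F4, and PPTS/EtOH would remove the two primary TBS groups to give the diol F5. MnO2 should oxidise only the electron-rich C8 allylic alcohol, giving the enal F6, and CBr4/PPh3 would then give the bromide F7. Zn in aq. NH4Cl/THF at high dilution would close the ring to the macrocyclic alcohol F8. Esterification with 23 (DCC/DMAP, or Mitsunobu if C8 forms with the opposite configuration) would give F9, and HF·pyridine would remove both silyl groups to give 30.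

2. Step 12. The addition may not pass cleanly through one chair transition state, so that the syn (C8-epimeric) alcohol F10 forms beside or instead of 22. The fallback is a stereoconvergent esterification that sets out from 16 and 20 and comes back at 24. The epimers would be separated; F10 would be acylated with retention (23, DCC, DMAP), while 22 follows the Mitsunobu inversion of step 13, and both streams meet at 24.

3. Step 17. Hydride may be delivered to the wrong face of the flexible macrocyclic enone, or may add in a conjugate sense to the α-methylene lactone. The fallback avoids the oxidation/reduction pair; it sets out from 27 and comes back at 29. The C1 epimers of 27 would be separated, the (1S) epimer being 29 itself. The (1R) epimer would be inverted by a Mitsunobu reaction with methoxyacetic acid (PPh3, DIAD) to the methoxyacetate F11, which is cleaved under neutral conditions (Yb(OTf)3, MeOH) to 29.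

Further compounds
F1 | step 15 | (5R)-5-[(1E)-2-[(TBDPS-oxy)methyl]-5-oxopent-1-en-1-yl]-3-[(TBS-oxy)methyl]furan-2(5H)-one | O=C1O[C@H](/C=C(\CCC=O)CO[Si](c2ccccc2)(c2ccccc2)C(C)(C)C)C=C1CO[Si](C)(C)C(C)(C)C
F2 | step 15 | (Z)-tert-butyl[(3-iodobut-2-en-1-yl)oxy]dimethylsilane | CC(C)(C)[Si](C)(C)OC/C=C(\I)C
F3 | step 15 | butenolide (1S)-allylic alcohol with C8–OTBS, C13–OTBS, C15–OTBDPS | O=C1O[C@H](/C=C(\CC[C@H](O)/C(C)=C\CO[Si](C)(C)C(C)(C)C)CO[Si](c2ccccc2)(c2ccccc2)C(C)(C)C)C=C1CO[Si](C)(C)C(C)(C)C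
F4 | step 15 | C1-O-TBS ether of F3 | O=C1O[C@H](/C=C(\CC[C@H](O[Si](C)(C)C(C)(C)C)/C(C)=C\CO[Si](C)(C)C(C)(C)C)CO[Si](c2ccccc2)(c2ccccc2)C(C)(C)C)C=C1CO[Si](C)(C)C(C)(C)C
F5 | step 15 | C8,C13-diol (C1–OTBS, C15–OTBDPS) | O=C1O[C@H](/C=C(\CC[C@H](O[Si](C)(C)C(C)(C)C)/C(C)=C\CO)CO[Si](c2ccccc2)(c2ccccc2)C(C)(C)C)C=C1CO
F6 | step 15 | (Z)-enal with free C13 hydroxymethyl | O=C1O[C@H](/C=C(\CC[C@H](O[Si](C)(C)C(C)(C)C)/C(C)=C\C=O)CO[Si](c2ccccc2)(c2ccccc2)C(C)(C)C)C=C1CO
F7 | step 15 | 3-(bromomethyl)butenolide (Z)-enal | O=C1O[C@H](/C=C(\CC[C@H](O[Si](C)(C)C(C)(C)C)/C(C)=C\C=O)CO[Si](c2ccccc2)(c2ccccc2)C(C)(C)C)C=C1CBr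
F8 | step 15 | macrocyclic C8 alcohol, 1-O-TBS, 15-O-TBDPS (1S,6R,7R,8R) | C=C1C(=O)O[C@@H]2/C=C(/CO[Si](c3ccccc3)(c3ccccc3)C(C)(C)C)CC[C@H](O[Si](C)(C)C(C)(C)C)/C(C)=C\[C@@H](O)[C@@H]12
F9 | step 15 | 1-O-TBS-15-O-TBDPS ether of the target | C=C1C(=O)O[C@@H]2/C=C(/CO[Si](c3ccccc3)(c3ccccc3)C(C)(C)C)CC[C@H](O[Si](C)(C)C(C)(C)C)/C(C)=C\[C@@H](OC(=O)[C@@H](C)CC)[C@@H]12
F10 | step 12 | C8 epimer of 22, (4R,5R)-4-[(1S,2Z)-1-hydroxy-3-iodobut-2-en-1-yl] lactone | C=C1C(=O)O[C@H](/C=C(\CCC(OCC)OCC)CO[Si](c2ccccc2)(c2ccccc2)C(C)(C)C)[C@H]1[C@H](O)/C=C(\I)C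
F11 | step 17 | (1S)-methoxyacetate of 29 | C=C1C(=O)O[C@@H]2/C=C(/CO[Si](c3ccccc3)(c3ccccc3)C(C)(C)C)CC[C@H](OC(=O)COC)/C(C)=C\[C@@H](OC(=O)[C@@H](C)CC)[C@@H]12
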